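Rings are lettered A to G in SMILES order. The route rests on cutting ring B, whose B1 ether (to ring A) sits meta to the B3 hydroxyl and para to the B4 ether (to ring C), with oxygen at B5 and hydrogen at B2 and B6: exactly the pattern a vinylketene–ynol ether benzannulation writes. In one photochemical operation a 2,4,6-trimethoxyphenyl ethynyl ether and a (Z)-1-diazo-3-methoxy-4-aryloxybut-3-en-2-one bearing the CDEFG pentamer are merged, four ring B bonds form and both crowded ether junctions arrive intact. The precursor comes from a copper-assembled pentamer phenol by vinylic substitution and diazo transfer; all other phenols travel as methyl ethers.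

Key step: step 17

Remarks and assumptions on the chemistry:
- Compounds 1, 4, 7, 8, 15, 22 and 25 are taken as purchasable.
- "CDEFG-aryloxy" means the oxygen-linked residue of phenol 14.
- The diazo ketone is reached by diazo transfer to a methyl ketone, not by acylating diazomethane, because the push–pull acyl group is a poor electrophile and the conjugated alkene a possible dipolarophile.
- The enol ether of 19 is assumed to form as the thermodynamically preferred Z isomer (aryloxy anti to acetyl). Any E isomer would converge on the same phenol in step 17.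

Step 1
Reactants: 1 2,3,4-trimethoxyphenol
Product: 2 6-bromo-2,3,4-trimethoxyphenol
Conditions: NBS, i-Pr2NH (cat.), CH2Cl2, 0 °C
Reagents that add atoms: N-bromosuccinimide O=C1CCC(=O)N1Br
Why: Amine-mediated electrophilic aromatic bromination is directed ortho to the free hydroxyl, whose para position is blocked by methoxy, so bromine should enter C6 and not the anisole-type C5 position.

Step 2
Reactants: 2 6-bromo-2,3,4-trimethoxyphenol
Product: 3 2-(benzyloxy)-1-bromo-3,4,5-trimethoxybenzene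
Conditions: BnBr, K2CO3, DMF, 25 °C
Reagents that add atoms: benzyl bromide BrCc1ccccc1
Why: Williamson etherification masks the future D6 oxygen as a benzyl ether that survives copper coupling and is removable by hydrogenolysis.

Step 3
Reactants: 3 2-(benzyloxy)-1-bromo-3,4,5-trimethoxybenzene; 4 2,6-dimethoxyphenol
Product: 5 2-(benzyloxy)-1-(2,6-dimethoxyphenoxy)-3,4,5-trimethoxybenzene
Conditions: CuI (cat.), picolinic acid, K3PO4, DMSO, 100 °C, Ar; excess 4
Reagents that add atoms: none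
Why: Ullmann diaryl ether coupling with the picolinic acid ligand, which tolerates 2,6-disubstituted phenols and ortho-substituted aryl bromides, forms the C4–O–D1 bond on small components where the cheap phenol can be used in excess.

Step 4
Reactants: 5 2-(benzyloxy)-1-(2,6-dimethoxyphenoxy)-3,4,5-trimethoxybenzene
Product: 6 6-(2,6-dimethoxyphenoxy)-2,3,4-trimethoxyphenol
Conditions: H2 (1 atm), Pd/C, EtOAc/MeOH, 25 °C
Reagents that add atoms: none
Why: Catalytic hydrogenolysis cleaves the benzylic C–O bond only, leaving methyl ethers and the diaryl ether untouched and freeing the D6 phenol.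

Step 5
Reactants: 7 5-iodo-1,2,3-trimethoxybenzene; 8 4-bromo-2,6-dimethoxyphenol
Product: 9 5-bromo-1,3-dimethoxy-2-(3,4,5-trimethoxyphenoxy)benzene
Conditions: CuI (cat.), picolinic acid, K3PO4, DMSO, 80 °C, Ar; slight excess 7
Reagents that add atoms: none
Why: Chemoselective Ullmann ether synthesis, in which the aryl iodide reacts far faster than the bromide of 8 (further deactivated as a para-bromophenoxide), should form the F4–O–G1 ether with the bromide retained.

Step 6
Reactants: 9 5-bromo-1,3-dimethoxy-2-(3,4,5-trimethoxyphenoxy)benzene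
Product: 10 5-iodo-1,3-dimethoxy-2-(3,4,5-trimethoxyphenoxy)benzene
Conditions: NaI, CuI (cat.), trans-N,N′-dimethylcyclohexane-1,2-diamine (cat.), 1,4-dioxane, 110 °C
Reagents that add atoms: sodium iodide [Na+].[I-]
Why: The copper-catalysed aromatic Finkelstein exchange is driven by precipitation of NaBr and restores the iodide-over-bromide discrimination needed for the next coupling.

Step 7
Reactants: 10 5-iodo-1,3-dimethoxy-2-(3,4,5-trimethoxyphenoxy)benzene; 8 4-bromo-2,6-dimethoxyphenol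
Product: 11 5-bromo-2-[3,5-dimethoxy-4-(3,4,5-trimethoxyphenoxy)phenoxy]-1,3-dimethoxybenzene
Conditions: CuI (cat.), picolinic acid, K3PO4, DMSO, 80 °C, Ar
Reagents that add atoms: none
Why: A second iodide-selective Ullmann ether synthesis forms the E4–O–F1 bond and leaves the E1 bromide as the handle for fragment union.

Step 8
Reactants: 6 6-(2,6-dimethoxyphenoxy)-2,3,4-trimethoxyphenol; 11 5-bromo-2-[3,5-dimethoxy-4-(3,4,5-trimethoxyphenoxy)phenoxy]-1,3-dimethoxybenzene
Product: 12 1-(2,6-dimethoxyphenoxy)-2-{4-[3,5-dimethoxy-4-(3,4,5-trimethoxyphenoxy)phenoxy]-3,5-dimethoxyphenoxy}-3,4,5-trimethoxybenzene (dodeca-O-methyl CDEFG pentamer with hydrogen at C1 of ring C)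
Conditions: CuI (cat.), picolinic acid, K3PO4, DMSO, 110 °C, Ar
Reagents that add atoms: none
Why: Ullmann coupling with the crowded D6 oxygen as the phenoxide and the unhindered E1 carbon as the bromide uses the sterically easier polarity for the D6–O–E1 bond.

Step 9
Reactants: 12 dodeca-O-methyl CDEFG pentamer
Product: 14 4-{2-[4-(3,5-dimethoxy-4-(3,4,5-trimethoxyphenoxy)phenoxy)-3,5-dimethoxyphenoxy]-3,4,5-trimethoxyphenoxy}-3,5-dimethoxyphenol (CDEFG phenol), via ring C pinacol boronate 13 (not isolated)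
Conditions: [Ir(OMe)(cod)]2 (cat.), 4,4′-di-tert-butyl-2,2′-bipyridine, B2pin2, THF, 80 °C; then 30% aq. H2O2, aq. NaHCO3, THF, 0 → 25 °C
Reagents that add atoms: bis(pinacolato)diboron CC1(C)OB(OC1(C)C)B1OC(C)(C)C(C)(C)O1 (boron of 13); hydrogen peroxide OO (oxygen of 14)
Why: Sterically governed iridium-catalysed C–H borylation should attack the only C–H bond of 12 without an ortho substituent (C1 of ring C, para to the ether oxygen), and boronate oxidation converts the C–B bond into the phenol at the same carbon.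

Step 10
Reactants: 15 methoxyacetone
Product: 16 (Z)-4-(dimethylamino)-3-methoxybut-3-en-2-one
Conditions: Me2NCH(OMe)2, neat, 100 °C
Reagents that add atoms: N,N-dimethylformamide dimethyl acetal COC(OC)N(C)C
Why: Aminomethylenation with the formamide acetal occurs at the more acidic methoxy-bearing methylene and gives the push–pull enaminone with the donor anti to the acetyl group.

Step 11
Reactants: 16 (Z)-4-(dimethylamino)-3-methoxybut-3-en-2-one
Product: 18 (Z)-4-chloro-3-methoxybut-3-en-2-one, via 4-hydroxy-3-methoxybut-3-en-2-one 17 (not isolated)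
Conditions: 1 M HCl, THF, 25 °C; extraction (CH2Cl2), drying; then (COCl)2, DMF (cat.), CH2Cl2, 0 → 25 °C
Reagents that add atoms: water O (hydroxyl oxygen of 17); oxalyl chloride O=C(Cl)C(Cl)=O (chlorine of 18)
Why: Acid hydrolysis of the vinylogous amide gives the hydroxymethylene ketone, and Vilsmeier-type chlorination (chloroiminium from oxalyl chloride and DMF) replaces the enol hydroxyl by chloride to give the β-chlorovinyl ketone.

Step 12
Reactants: 14 CDEFG phenol; 18 (Z)-4-chloro-3-methoxybut-3-en-2-one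
Product: 19 (Z)-3-methoxy-4-(CDEFG-aryloxy)but-3-en-2-one
Conditions: K2CO3, DABCO (cat.), MeCN, 25 °C; excess 18
Reagents that add atoms: none
Why: Vinylic addition–elimination, relayed through the DABCO vinylammonium salt, lets the unhindered phenoxide replace chloride and should give the thermodynamically favoured Z enol ether with the aryloxy group anti to the carbonyl.

Step 13
Reactants: 19 (Z)-3-methoxy-4-(CDEFG-aryloxy)but-3-en-2-one
Product: 21 (Z)-1-diazo-3-methoxy-4-(CDEFG-aryloxy)but-3-en-2-one, via trifluoroacetyl diketone 20 (not isolated)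
Conditions: LiN(SiMe3)2, THF, −78 °C; CF3CO2CH2CF3, −78 °C; cold 1 M HCl work-up; then 4-acetamidobenzenesulfonyl azide, Et3N, H2O (1 equiv), MeCN, 25 °C
Reagents that add atoms: 2,2,2-trifluoroethyl trifluoroacetate O=C(OCC(F)(F)F)C(F)(F)F (trifluoroacetyl group of 20); 4-acetamidobenzenesulfonyl azide CC(=O)Nc1ccc(cc1)S(=O)(=O)N=[N+]=[N-] (diazo nitrogens of 21)
Why: Detrifluoroacetylative diazo transfer (kinetic enolisation at the methyl group, Claisen trifluoroacetylation, then Regitz-type transfer with loss of the trifluoroacetyl group) is the standard entry to α′-diazo enones and spares the conjugated enol ether.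

Step 14
Reactants: 22 2,4,6-trimethoxybenzaldehyde
Product: 24 2,4,6-trimethoxyphenol, via 2,4,6-trimethoxyphenyl formate 23 (not isolated)
Conditions: 30% aq. H2O2, H2SO4 (cat.), MeOH, 25 °C
Reagents that add atoms: hydrogen peroxide OO
Why: In this acid-catalysed Dakin (Baeyer–Villiger-type) oxidation the very electron-rich aryl group migrates to oxygen and the formate is methanolysed in the same pot.

Step 15
Reactants: 24 2,4,6-trimethoxyphenol; 25 trichloroethylene
Product: 26 2-[(E)-1,2-dichloroethenoxy]-1,3,5-trimethoxybenzene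
Conditions: KH, THF, 0 °C; then trichloroethylene, −50 → 25 °C
Reagents that add atoms: none
Why: Base converts trichloroethylene into dichloroacetylene, to which the phenoxide adds in anti fashion (addition–elimination overall), giving the (E)-1,2-dichlorovinyl ether even from a 2,6-disubstituted phenol.

Step 16
Reactants: 26 2-[(E)-1,2-dichloroethenoxy]-1,3,5-trimethoxybenzene
Product: 29 2-(ethynyloxy)-1,3,5-trimethoxybenzene (2,4,6-trimethoxyphenyl ethynyl ether), via chloroethynyl 2,4,6-trimethoxyphenyl ether 27 (not isolated), via lithium (2,4,6-trimethoxyphenoxy)acetylide 28 (not isolated)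
Conditions: n-BuLi (2.3 equiv), THF, −78 → −40 °C; then H2O, −78 °C
Reagents that add atoms: n-butyllithium [Li]CCCC (lithium of 28)
Why: Dehydrochlorination gives the chloroalkyne, chlorine–lithium exchange gives the lithium alkynyl ether and cold protonation releases the terminal ynol ether, which as an aryl ether has no β-hydrogen for retro-ene loss.

Step 17
Reactants: 21 (Z)-1-diazo-3-methoxy-4-(CDEFG-aryloxy)but-3-en-2-one; 29 2,4,6-trimethoxyphenyl ethynyl ether
Product: 34 2-(CDEFG-aryloxy)-3-methoxy-5-(2,4,6-trimethoxyphenoxy)phenol (hexadeca-O-methyl heptamer with free B3 hydroxyl), via vinylketene 30 (not isolated), via cyclobutenone 31 (not isolated), via dienylketene 32 (not isolated), via cyclohexadienone 33 (not isolated)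
Conditions: hν (365 nm), ClCH2CH2Cl (dilute), 25 °C, Ar; then 80 °C; excess 29
Reagents that add atoms: none
Why: Irradiation expels N2 and the alkenyl group shifts to the former diazo carbon (photochemical Wolff rearrangement, B5–B6), giving vinylketene 30, whose central carbon is attacked by the nucleophilic CH terminus of ynol ether 29 in a (2+2) cycloaddition (B2–B3, B1–B6) to cyclobutenone 31. Four-electron electrocyclic opening of 31 gives dienylketene 32, and ring B is closed by a thermally allowed disrotatory six-electron electrocyclisation (B3–B4) to dienone 33, which tautomerises to phenol 34. The closest known reaction type is the Danheiser benzannulation in its photo-Wolff form, in which α′-diazo enones and alkynyl ethers give 3-alkoxyphenols. No stereocentre is set, the sp3 carbons of 31 and 33 being erased on aromatisation. The selectivity required is regiochemical and is secured by the polarisation of the ynol ether, which bonds through its CH carbon to the ketene carbonyl carbon so that the ring A ether ends meta to the new hydroxyl and para to the ring C ether; the Z geometry of 21 keeps the aryloxy group remote from the carbene-like centre and on the outer side of the cyclising triene. Light of 365 nm is absorbed by the diazo ketone but not by the aryl ether chromophores, and excess 29 outcompetes acylation of the product phenol by the ketene.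

Step 18
Reactants: 34 hexadeca-O-methyl heptamer with free B3 hydroxyl
Product: 35 2-{4-[2-(4-{3,5-dihydroxy-4-(3,4,5-trihydroxyphenoxy)phenoxy}-3,5-dihydroxyphenoxy)-3,4,5-trihydroxyphenoxy]-3,5-dihydroxyphenoxy}-5-(2,4,6-trihydroxyphenoxy)benzene-1,3-diol (CNP0304148.0)
Conditions: BBr3 (excess), CH2Cl2, −78 → 25 °C, Ar; then degassed H2O, 0 °C; reverse-phase purification under Ar
Reagents that add atoms: none
Why: Lewis-acid ether cleavage with BBr3 removes each methyl group by bromide attack at the sp3 carbon of the boron-complexed ether, while the diaryl ether bonds offer no such carbon and should persist, so hydrolysis liberates the heptadecahydroxy target.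

Compound list
1 | 2,3,4-trimethoxyphenol | COc1ccc(O)c(OC)c1OC | starting material
2 | 6-bromo-2,3,4-trimethoxyphenol | COc1cc(Br)c(O)c(OC)c1OC | intermediate
3 | 2-(benzyloxy)-1-bromo-3,4,5-trimethoxybenzene | COc1cc(Br)c(OCc2ccccc2)c(OC)c1OC | intermediate
4 | 2,6-dimethoxyphenol | COc1cccc(OC)c1O | starting material
5 | 2-(benzyloxy)-1-(2,6-dimethoxyphenoxy)-3,4,5-trimethoxybenzene | COc1cccc(OC)c1Oc1cc(OC)c(OC)c(OC)c1OCc1ccccc1 | intermediate
6 | 6-(2,6-dimethoxyphenoxy)-2,3,4-trimethoxyphenol | COc1cccc(OC)c1Oc1cc(OC)c(OC)c(OC)c1O | intermediate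
7 | 5-iodo-1,2,3-trimethoxybenzene | COc1cc(I)cc(OC)c1OC | starting material
8 | 4-bromo-2,6-dimethoxyphenol | COc1cc(Br)cc(OC)c1O | starting material
9 | 5-bromo-1,3-dimethoxy-2-(3,4,5-trimethoxyphenoxy)benzene | COc1cc(Br)cc(OC)c1Oc1cc(OC)c(OC)c(OC)c1 | intermediate
10 | 5-iodo-1,3-dimethoxy-2-(3,4,5-trimethoxyphenoxy)benzene | COc1cc(I)cc(OC)c1Oc1cc(OC)c(OC)c(OC)c1 | intermediate
11 | 5-bromo-2-[3,5-dimethoxy-4-(3,4,5-trimethoxyphenoxy)phenoxy]-1,3-dimethoxybenzene | COc1cc(Br)cc(OC)c1Oc1cc(OC)c(Oc2cc(OC)c(OC)c(OC)c2)c(OC)c1 | intermediate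
12 | 1-(2,6-dimethoxyphenoxy)-2-{4-[3,5-dimethoxy-4-(3,4,5-trimethoxyphenoxy)phenoxy]-3,5-dimethoxyphenoxy}-3,4,5-trimethoxybenzene | COc1cccc(OC)c1Oc1cc(OC)c(OC)c(OC)c1Oc1cc(OC)c(Oc2cc(OC)c(Oc3cc(OC)c(OC)c(OC)c3)c(OC)c2)c(OC)c1 | intermediate
13 | pinacol boronate of 12 at C1 of ring C | CC1(C)OB(OC1(C)C)c1cc(OC)c(Oc2cc(OC)c(OC)c(OC)c2Oc2cc(OC)c(Oc3cc(OC)c(Oc4cc(OC)c(OC)c(OC)c4)c(OC)c3)c(OC)c2)c(OC)c1 | intermediate (not isolated)
14 | 4-{2-[4-(3,5-dimethoxy-4-(3,4,5-trimethoxyphenoxy)phenoxy)-3,5-dimethoxyphenoxy]-3,4,5-trimethoxyphenoxy}-3,5-dimethoxyphenol (CDEFG phenol) | Oc1cc(OC)c(Oc2cc(OC)c(OC)c(OC)c2Oc2cc(OC)c(Oc3cc(OC)c(Oc4cc(OC)c(OC)c(OC)c4)c(OC)c3)c(OC)c2)c(OC)c1 | intermediate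
15 | methoxyacetone | COCC(C)=O | starting material
16 | (Z)-4-(dimethylamino)-3-methoxybut-3-en-2-one | CC(=O)/C(OC)=C/N(C)C | intermediate
17 | (E)-4-hydroxy-3-methoxybut-3-en-2-one (chelated enol of 2-methoxy-3-oxobutanal) | CC(=O)/C(OC)=C\O | intermediate (not isolated)
18 | (Z)-4-chloro-3-methoxybut-3-en-2-one | CC(=O)/C(OC)=C/Cl | intermediate
19 | (Z)-3-methoxy-4-(CDEFG-aryloxy)but-3-en-2-one | CC(=O)/C(OC)=C/Oc1cc(OC)c(Oc2cc(OC)c(OC)c(OC)c2Oc2cc(OC)c(Oc3cc(OC)c(Oc4cc(OC)c(OC)c(OC)c4)c(OC)c3)c(OC)c2)c(OC)c1 | intermediate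
20 | (Z)-1,1,1-trifluoro-5-methoxy-6-(CDEFG-aryloxy)hex-5-ene-2,4-dione | O=C(CC(=O)/C(OC)=C/Oc1cc(OC)c(Oc2cc(OC)c(OC)c(OC)c2Oc2cc(OC)c(Oc3cc(OC)c(Oc4cc(OC)c(OC)c(OC)c4)c(OC)c3)c(OC)c2)c(OC)c1)C(F)(F)F | intermediate (not isolated)
21 | (Z)-1-diazo-3-methoxy-4-(CDEFG-aryloxy)but-3-en-2-one | [N-]=[N+]=CC(=O)/C(OC)=C/Oc1cc(OC)c(Oc2cc(OC)c(OC)c(OC)c2Oc2cc(OC)c(Oc3cc(OC)c(Oc4cc(OC)c(OC)c(OC)c4)c(OC)c3)c(OC)c2)c(OC)c1 | intermediate
22 | 2,4,6-trimethoxybenzaldehyde | COc1cc(OC)c(C=O)c(OC)c1 | starting material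
23 | 2,4,6-trimethoxyphenyl formate | O=COc1c(OC)cc(OC)cc1OC | intermediate (not isolated)
24 | 2,4,6-trimethoxyphenol | COc1cc(OC)c(O)c(OC)c1 | intermediate
25 | trichloroethylene | ClC=C(Cl)Cl | starting material
26 | 2-[(E)-1,2-dichloroethenoxy]-1,3,5-trimethoxybenzene | Cl/C=C(/Cl)Oc1c(OC)cc(OC)cc1OC | intermediate
27 | 2-(chloroethynyloxy)-1,3,5-trimethoxybenzene | ClC#COc1c(OC)cc(OC)cc1OC | intermediate (not isolated)
28 | lithium (2,4,6-trimethoxyphenoxy)acetylide | [Li]C#COc1c(OC)cc(OC)cc1OC | intermediate (not isolated)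
29 | 2-(ethynyloxy)-1,3,5-trimethoxybenzene | C#COc1c(OC)cc(OC)cc1OC | intermediate
30 | (Z)-3-methoxy-4-(CDEFG-aryloxy)buta-1,3-dien-1-one | O=C=C/C(OC)=C/Oc1cc(OC)c(Oc2cc(OC)c(OC)c(OC)c2Oc2cc(OC)c(Oc3cc(OC)c(Oc4cc(OC)c(OC)c(OC)c4)c(OC)c3)c(OC)c2)c(OC)c1 | intermediate (not isolated)
31 | rac-4-[(Z)-1-methoxy-2-(CDEFG-aryloxy)ethenyl]-3-(2,4,6-trimethoxyphenoxy)cyclobut-2-en-1-one | O=C1C=C(Oc2c(OC)cc(OC)cc2OC)C1/C(OC)=C/Oc1cc(OC)c(Oc2cc(OC)c(OC)c(OC)c2Oc2cc(OC)c(Oc3cc(OC)c(Oc4cc(OC)c(OC)c(OC)c4)c(OC)c3)c(OC)c2)c(OC)c1 | intermediate (not isolated)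
32 | (3E,5Z)-5-methoxy-6-(CDEFG-aryloxy)-3-(2,4,6-trimethoxyphenoxy)hexa-1,3,5-trien-1-one | O=C=C/C(Oc1c(OC)cc(OC)cc1OC)=C\C(OC)=C\Oc1cc(OC)c(Oc2cc(OC)c(OC)c(OC)c2Oc2cc(OC)c(Oc3cc(OC)c(Oc4cc(OC)c(OC)c(OC)c4)c(OC)c3)c(OC)c2)c(OC)c1 | intermediate (not isolated)
33 | rac-5-methoxy-6-(CDEFG-aryloxy)-3-(2,4,6-trimethoxyphenoxy)cyclohexa-2,4-dien-1-one | O=C1C=C(Oc2c(OC)cc(OC)cc2OC)C=C(OC)C1Oc1cc(OC)c(Oc2cc(OC)c(OC)c(OC)c2Oc2cc(OC)c(Oc3cc(OC)c(Oc4cc(OC)c(OC)c(OC)c4)c(OC)c3)c(OC)c2)c(OC)c1 | intermediate (not isolated)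
34 | 2-(CDEFG-aryloxy)-3-methoxy-5-(2,4,6-trimethoxyphenoxy)phenol (hexadeca-O-methyl heptamer, free B3 hydroxyl) | COc1cc(OC)c(Oc2cc(O)c(Oc3cc(OC)c(Oc4cc(OC)c(OC)c(OC)c4Oc4cc(OC)c(Oc5cc(OC)c(Oc6cc(OC)c(OC)c(OC)c6)c(OC)c5)c(OC)c4)c(OC)c3)c(OC)c2)c(OC)c1 | intermediate
35 | 2-{4-[2-(4-{3,5-dihydroxy-4-(3,4,5-trihydroxyphenoxy)phenoxy}-3,5-dihydroxyphenoxy)-3,4,5-trihydroxyphenoxy]-3,5-dihydroxyphenoxy}-5-(2,4,6-trihydroxyphenoxy)benzene-1,3-diol (CNP0304148.0) | Oc1cc(O)c(Oc2cc(O)c(Oc3cc(O)c(Oc4cc(O)c(O)c(O)c4Oc4cc(O)c(Oc5cc(O)c(Oc6cc(O)c(O)c(O)c6)c(O)c5)c(O)c4)c(O)c3)c(O)c2)c(O)c1 | target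

Total step count: 18.
Longest linear sequence: 10 steps (1, 2, 3, 4, 8, 9, 12, 13, 17, 18).

Steps most likely to fail

Step 17. The photochemical Wolff rearrangement may be inefficient next to the large polyaryl ether, or the vinylketene may be diverted into dimerisation or acylation of the product phenol before the (2+2) addition. The fallback drops the annulation, brings ring B in preformed and makes every ether by Ullmann coupling. It sets out from 8, 24, 3 and 11 and rejoins the route at 35.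
- Benzylation of 8 (BnBr, K2CO3, DMF) gives 2-(benzyloxy)-5-bromo-1,3-dimethoxybenzene F1.
- Coupling of 24 with F1 (CuI, picolinic acid, K3PO4, DMSO) gives 2-(benzyloxy)-1,3-dimethoxy-5-(2,4,6-trimethoxyphenoxy)benzene F2. Hydrogenolysis (H2, Pd/C) gives 2,6-dimethoxy-4-(2,4,6-trimethoxyphenoxy)phenol F3.
- A second coupling with F1 gives 2-(benzyloxy)-5-[2,6-dimethoxy-4-(2,4,6-trimethoxyphenoxy)phenoxy]-1,3-dimethoxybenzene F4. Hydrogenolysis gives 4-[2,6-dimethoxy-4-(2,4,6-trimethoxyphenoxy)phenoxy]-2,6-dimethoxyphenol F5.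
- Coupling of F5 with bromide 3 gives the ABCD benzyl ether F6. Hydrogenolysis gives the ABCD phenol F7.
- Coupling of F7 with bromide 11 gives the heptadeca-O-methyl heptamer F8, which BBr3 (as in step 18) converts into 35.

Step 9. Borylation of the dodecamethoxy pentamer may stall through catalyst binding by the many ether oxygens, or stray to C–H bonds flanked by methoxy. The fallback carries the C1 oxygen of ring C through the assembly as a formyl group. It sets out from 3 and 11 and rejoins the route at 14.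
- Ullmann coupling of purchased 4-hydroxy-3,5-dimethoxybenzaldehyde with 3 gives 4-[2-(benzyloxy)-3,4,5-trimethoxyphenoxy]-3,5-dimethoxybenzaldehyde F9.
- Hydrogenolysis in EtOAc, stopped after one equivalent of hydrogen, gives 4-(2-hydroxy-3,4,5-trimethoxyphenoxy)-3,5-dimethoxybenzaldehyde F10.
- Coupling with 11 gives the CDEFG aldehyde F11.
- Baeyer–Villiger oxidation (mCPBA, NaHCO3, CH2Cl2) gives the formate of the CDEFG phenol F12. Methanolysis (K2CO3, MeOH) delivers 14.

Step 18. Cleavage of sixteen ethers may stop short, leaving partly methylated congeners that co-elute with the polyphenol, and the free polyphenol may be lost to air oxidation during isolation. The fallback isolates the product as a stable ester. It sets out from 34 and rejoins the route at 35.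
- The crude product of the BBr3 treatment is acetylated (Ac2O, pyridine, DMAP) to the heptadeca-O-acetate F13.
- F13 is purified on silica, where under-demethylated material separates and can be returned to BBr3.
- Acid-catalysed methanolysis (HCl in MeOH from AcCl, degassed) releases 35 with only volatile by-products.

Further compounds
F1 | step 17 | 2-(benzyloxy)-5-bromo-1,3-dimethoxybenzene | COc1cc(Br)cc(OC)c1OCc1ccccc1
F2 | step 17 | 2-(benzyloxy)-1,3-dimethoxy-5-(2,4,6-trimethoxyphenoxy)benzene | COc1cc(OC)c(Oc2cc(OC)c(OCc3ccccc3)c(OC)c2)c(OC)c1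
F3 | step 17 | 2,6-dimethoxy-4-(2,4,6-trimethoxyphenoxy)phenol | COc1cc(OC)c(Oc2cc(OC)c(O)c(OC)c2)c(OC)c1
F4 | step 17 | 2-(benzyloxy)-5-[2,6-dimethoxy-4-(2,4,6-trimethoxyphenoxy)phenoxy]-1,3-dimethoxybenzene | COc1cc(OC)c(Oc2cc(OC)c(Oc3cc(OC)c(OCc4ccccc4)c(OC)c3)c(OC)c2)c(OC)c1
F5 | step 17 | 4-[2,6-dimethoxy-4-(2,4,6-trimethoxyphenoxy)phenoxy]-2,6-dimethoxyphenol | COc1cc(OC)c(Oc2cc(OC)c(Oc3cc(OC)c(O)c(OC)c3)c(OC)c2)c(OC)c1
F6 | step 17 | ABCD benzyl ether (benzyloxy at D6) | COc1cc(OC)c(Oc2cc(OC)c(Oc3cc(OC)c(Oc4cc(OC)c(OC)c(OC)c4OCc4ccccc4)c(OC)c3)c(OC)c2)c(OC)c1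
F7 | step 17 | ABCD phenol (hydroxyl at D6) | COc1cc(OC)c(Oc2cc(OC)c(Oc3cc(OC)c(Oc4cc(OC)c(OC)c(OC)c4O)c(OC)c3)c(OC)c2)c(OC)c1
F8 | step 17 | heptadeca-O-methyl heptamer | COc1cc(OC)c(Oc2cc(OC)c(Oc3cc(OC)c(Oc4cc(OC)c(OC)c(OC)c4Oc4cc(OC)c(Oc5cc(OC)c(Oc6cc(OC)c(OC)c(OC)c6)c(OC)c5)c(OC)c4)c(OC)c3)c(OC)c2)c(OC)c1
F9 | step 9 | 4-[2-(benzyloxy)-3,4,5-trimethoxyphenoxy]-3,5-dimethoxybenzaldehyde | O=Cc1cc(OC)c(Oc2cc(OC)c(OC)c(OC)c2OCc2ccccc2)c(OC)c1
F10 | step 9 | 4-(2-hydroxy-3,4,5-trimethoxyphenoxy)-3,5-dimethoxybenzaldehyde | O=Cc1cc(OC)c(Oc2cc(OC)c(OC)c(OC)c2O)c(OC)c1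
F11 | step 9 | CDEFG aldehyde (formyl at C1 of ring C) | O=Cc1cc(OC)c(Oc2cc(OC)c(OC)c(OC)c2Oc2cc(OC)c(Oc3cc(OC)c(Oc4cc(OC)c(OC)c(OC)c4)c(OC)c3)c(OC)c2)c(OC)c1
F12 | step 9 | formate ester of the CDEFG phenol | O=COc1cc(OC)c(Oc2cc(OC)c(OC)c(OC)c2Oc2cc(OC)c(Oc3cc(OC)c(Oc4cc(OC)c(OC)c(OC)c4)c(OC)c3)c(OC)c2)c(OC)c1
F13 | step 18 | heptadeca-O-acetate of the target | CC(=O)Oc1cc(OC(C)=O)c(Oc2cc(OC(C)=O)c(Oc3cc(OC(C)=O)c(Oc4cc(OC(C)=O)c(OC(C)=O)c(OC(C)=O)c4Oc4cc(OC(C)=O)c(Oc5cc(OC(C)=O)c(Oc6cc(OC(C)=O)c(OC(C)=O)c(OC(C)=O)c6)c(OC(C)=O)c5)c(OC(C)=O)c4)c(OC(C)=O)c3)c(OC(C)=O)c2)c(OC(C)=O)c1
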